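**Assumptions:** The target, 7-hydroxy-2-(3,5-dihydroxy-4-methoxyphenyl)-5,8-dimethoxy-4H-chromen-4-one, has no stereocentre and no stereogenic double bond, so the "single enantiomer" clause needs no action and no step creates a stereocentre. 2-Methoxyresorcinol and 3,5-dihydroxy-4-methoxybenzaldehyde are taken as purchasable. Reagents are named with SMILES in each step and are not numbered.

## Retrosynthetic overview

1. Target 13 ⇐ ynone 11 by acid-triggered removal of four MOM groups and 6-endo-dig oxa-Michael closure (O1–C2 bond). The pyranone is the only ring made, and it is made last.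
2. Ynone 11 ⇐ aryl iodide 7 + CO + arylacetylene 10 by Pd-catalysed three-component carbonylative Sonogashira coupling (key step; CO becomes C4, forming C4a–C4 and C4–C3).
3. Iodide 7 ⇐ directed ortho-metalation/iodination of arene 5 ⇐ 2-methoxyresorcinol 1, with the isolated A-ring oxygen installed by sterically controlled Ir C–H borylation/oxidation.
4. Alkyne 10 ⇐ Ohira–Bestmann homologation of MOM-protected 3,5-dihydroxy-4-methoxybenzaldehyde 8.
5. This avoids the usual 2-hydroxyacetophenone routes (Baker–Venkataraman, chalcone oxidation); both benzene rings are bought.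

## Route

**Step 1**
Reactants: 1 2-methoxyresorcinol (2-methoxybenzene-1,3-diol)
Product: 2 2-methoxy-1,3-bis(methoxymethoxy)benzene
Conditions: MOMCl (2.5 equiv), i-Pr2NEt (3 equiv), CH2Cl2, 0 °C → rt
Reagents that add atoms: chloromethyl methyl ether (MOMCl), COCCl
Why: Williamson-type O-alkylation of both phenols gives the bis-MOM acetal, which is base-stable, directs lithiation later and is acid-labile at the end.

**Step 2**
Reactants: 2 2-methoxy-1,3-bis(methoxymethoxy)benzene
Product: 4 4-methoxy-3,5-bis(methoxymethoxy)phenol, via arylboronate 3 (not isolated)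
Conditions: [Ir(OMe)(cod)]2 (1.5 mol%), dtbpy (3 mol%), B2pin2 (1.0 equiv), THF, 80 °C; then 30% H2O2, aq NaOH, 0 °C → rt, NH4Cl work-up
Reagents that add atoms: bis(pinacolato)diboron, CC1(C)OB(OC1(C)C)B1OC(C)(C)C(C)(C)O1 (boron of intermediate 3); hydrogen peroxide, OO (phenol oxygen of 4)
Why: Ir-catalysed aromatic C–H borylation is sterically controlled and C5–H is the only ring C–H without an ortho substituent, so a single boronate forms and is oxidised ipso to the phenol in the same pot.

**Step 3**
Reactants: 4 4-methoxy-3,5-bis(methoxymethoxy)phenol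
Product: 5 2,5-dimethoxy-1,3-bis(methoxymethoxy)benzene
Conditions: MeI (1.5 equiv), K2CO3, DMF, rt
Reagents that add atoms: iodomethane, CI
Why: Williamson O-methylation of the only free phenol.

**Step 4**
Reactants: 5 2,5-dimethoxy-1,3-bis(methoxymethoxy)benzene
Product: 7 2-iodo-1,4-dimethoxy-3,5-bis(methoxymethoxy)benzene, via aryllithium 6 (not isolated)
Conditions: n-BuLi (1.1 equiv), THF, 0 °C, 1 h; then I2, −78 °C → rt
Reagents that add atoms: n-butyllithium, [Li]CCCC (lithium of intermediate 6); iodine, II
Why: Directed ortho-metalation: the two ring C–H positions are equivalent and each lies between OMOM and OMe, so one aryllithium forms and is trapped by iodine.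

**Step 5**
Reactants: 8 3,5-dihydroxy-4-methoxybenzaldehyde
Product: 9 4-methoxy-3,5-bis(methoxymethoxy)benzaldehyde
Conditions: MOMCl (2.5 equiv), i-Pr2NEt (3 equiv), CH2Cl2, 0 °C → rt
Reagents that add atoms: chloromethyl methyl ether (MOMCl), COCCl
Why: O-alkylation of both phenols as MOM acetals, which survive the basic homologation and the Pd step and fall off together with the A-ring MOM groups.

**Step 6**
Reactants: 9 4-methoxy-3,5-bis(methoxymethoxy)benzaldehyde
Product: 10 5-ethynyl-2-methoxy-1,3-bis(methoxymethoxy)benzene
Conditions: dimethyl (1-diazo-2-oxopropyl)phosphonate (1.3 equiv), K2CO3 (2 equiv), MeOH, 0 °C → rt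
Reagents that add atoms: dimethyl (1-diazo-2-oxopropyl)phosphonate (Ohira–Bestmann reagent), CC(=O)C(=[N+]=[N-])P(=O)(OC)OC (supplies the terminal alkyne carbon)
Why: Ohira–Bestmann (Seyferth–Gilbert) homologation of a non-enolisable aryl aldehyde under mild carbonate conditions gives the terminal alkyne.

**Step 7 (key step)**
Reactants: 7 2-iodo-1,4-dimethoxy-3,5-bis(methoxymethoxy)benzene; 10 5-ethynyl-2-methoxy-1,3-bis(methoxymethoxy)benzene (1.3 equiv, added slowly)
Product: 11 1-[3,6-dimethoxy-2,4-bis(methoxymethoxy)phenyl]-3-[4-methoxy-3,5-bis(methoxymethoxy)phenyl]prop-2-yn-1-one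
Conditions: PdCl2(PPh3)2 (5 mol%), CuI (2 mol%), Et3N (3 equiv), CO (1 atm, balloon), THF, rt → 45 °C
Reagents that add atoms: carbon monoxide, [C-]#[O+]
Why: Carbonylative Sonogashira coupling: CO insertion into the electron-rich, doubly ortho-substituted aryl–Pd bond is faster than direct alkynylation, so the acyl–Pd species is intercepted by the copper acetylide to give the ynone.

**Step 8**
Reactants: 11 the tetrakis-MOM ynone
Product: 13 7-hydroxy-2-(3,5-dihydroxy-4-methoxyphenyl)-5,8-dimethoxy-4H-chromen-4-one (target), via free hydroxy ynone 12 (not isolated)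
Conditions: 2 M HCl, MeOH/THF (1:1), 55 °C
Reagents that add atoms: none
Why: Acid-catalysed acetal exchange removes all four MOM groups, and the phenol ortho to the carbonyl then adds 6-endo-dig to the protonated ynone (oxa-Michael cycloisomerisation), which under acid gives the pyranone rather than the aurone and leaves the aryl methyl ethers intact.

## Compound list

1 | 2-methoxyresorcinol (2-methoxybenzene-1,3-diol) | COc1c(O)cccc1O | starting material
2 | 2-methoxy-1,3-bis(methoxymethoxy)benzene | COCOc1cccc(OCOC)c1OC | intermediate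
3 | 2-[4-methoxy-3,5-bis(methoxymethoxy)phenyl]-4,4,5,5-tetramethyl-1,3,2-dioxaborolane | COCOc1cc(B2OC(C)(C)C(C)(C)O2)cc(OCOC)c1OC | intermediate (not isolated)
4 | 4-methoxy-3,5-bis(methoxymethoxy)phenol | COCOc1cc(O)cc(OCOC)c1OC | intermediate
5 | 2,5-dimethoxy-1,3-bis(methoxymethoxy)benzene | COCOc1cc(OC)cc(OCOC)c1OC | intermediate
6 | [2,5-dimethoxy-4,6-bis(methoxymethoxy)phenyl]lithium (lithium between OMe and OMOM) | COCOc1cc(OC)c([Li])c(OCOC)c1OC | intermediate (not isolated)
7 | 2-iodo-1,4-dimethoxy-3,5-bis(methoxymethoxy)benzene | COCOc1cc(OC)c(I)c(OCOC)c1OC | intermediate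
8 | 3,5-dihydroxy-4-methoxybenzaldehyde | COc1c(O)cc(C=O)cc1O | starting material
9 | 4-methoxy-3,5-bis(methoxymethoxy)benzaldehyde | COCOc1cc(C=O)cc(OCOC)c1OC | intermediate
10 | 5-ethynyl-2-methoxy-1,3-bis(methoxymethoxy)benzene | COCOc1cc(C#C)cc(OCOC)c1OC | intermediate
11 | 1-[3,6-dimethoxy-2,4-bis(methoxymethoxy)phenyl]-3-[4-methoxy-3,5-bis(methoxymethoxy)phenyl]prop-2-yn-1-one | COCOc1cc(OC)c(C(=O)C#Cc2cc(OCOC)c(OC)c(OCOC)c2)c(OCOC)c1OC | intermediate
12 | 1-(2,4-dihydroxy-3,6-dimethoxyphenyl)-3-(3,5-dihydroxy-4-methoxyphenyl)prop-2-yn-1-one | COc1cc(O)c(OC)c(O)c1C(=O)C#Cc1cc(O)c(OC)c(O)c1 | intermediate (not isolated)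
13 | 7-hydroxy-2-(3,5-dihydroxy-4-methoxyphenyl)-5,8-dimethoxy-4H-chromen-4-one (7,3',5'-trihydroxy-5,8,4'-trimethoxyflavone) | COc1c(O)cc(-c2cc(=O)c3c(OC)cc(O)c(OC)c3o2)cc1O | target

## Summary

Total step count: 8.
Longest linear sequence: 6 steps (steps 1, 2, 3, 4, 7, 8).

**Three steps most likely to fail**

Step 7 (carbonylative coupling of a crowded, very electron-rich aryl iodide; risks are slow oxidative addition, direct Sonogashira product or alkyne dimer). The fallback drops palladium and CO and makes the aryl–carbonyl bond by acylating the aryllithium. It sets out from alkyne 10, which is deprotonated (n-BuLi, THF, −78 °C) and quenched with N-methoxy-N-methylcarbamoyl chloride to give the Weinreb ynamide N-methoxy-3-[4-methoxy-3,5-bis(methoxymethoxy)phenyl]-N-methylprop-2-ynamide F1. Arene 5 is lithiated as in step 4 to aryllithium 6, and F1 is added at −78 °C; the chelated tetrahedral adduct collapses on work-up, and the route is rejoined at ynone 11.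

Step 8 (one-pot fourfold deprotection and ring closure; risks are incomplete closure, aurone formation or decomposition of the free polyphenolic ynone). The fallback fixes the regiochemistry before any phenol is freed. It sets out from ynone 11, which is treated with Et2NH in EtOH at rt to give, by conjugate addition, the enaminone (E)-3-(diethylamino)-1-[3,6-dimethoxy-2,4-bis(methoxymethoxy)phenyl]-3-[4-methoxy-3,5-bis(methoxymethoxy)phenyl]prop-2-en-1-one F2. Heating F2 in 2 M HCl/MeOH removes the MOM groups, and the ortho phenol closes by addition–elimination with loss of diethylamine, which can only give the six-membered ring; the route is rejoined at target 13.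

Step 4 (lithiation at a position flanked on both sides; risks are incomplete metalation or attack on the MOM groups). The fallback replaces deprotonative metalation by electrophilic aromatic substitution. It sets out from arene 5, which is treated with N-iodosuccinimide (1.05 equiv) in MeCN at 0 °C → rt; the ring is tetra-oxygenated and its two free positions are equivalent, so mono-iodination gives iodide 7 directly, where the route is rejoined. No new compound is formed on this path (line F0 below).

## Further compounds

F1 | step 7 | N-methoxy-3-[4-methoxy-3,5-bis(methoxymethoxy)phenyl]-N-methylprop-2-ynamide | CON(C)C(=O)C#Cc1cc(OCOC)c(OC)c(OCOC)c1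
F2 | step 8 | (E)-3-(diethylamino)-1-[3,6-dimethoxy-2,4-bis(methoxymethoxy)phenyl]-3-[4-methoxy-3,5-bis(methoxymethoxy)phenyl]prop-2-en-1-one | COCOc1cc(OC)c(C(=O)/C=C(/N(CC)CC)c2cc(OCOC)c(OC)c(OCOC)c2)c(OCOC)c1OC
F0 | step 4 | none | none
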